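## Retrosynthetic overview

- The ring carbons are called C1–C10 (C10 bears the methyl C14, C4 the hydroxymethyl C15, C7 the lactone carbons C11–C13). The ten-membered carbocycle (ring A) is opened at C3–C4, giving a seco aldehyde (C3) / Z-alkenyl iodide (C4) that already carries the lactone (ring B), the epoxide (ring C) and the C8 methacrylate. Ring A closes by an intramolecular Nozaki–Hiyama–Kishi coupling.
- Enabling feature: C3 is a secondary carbinol on the Z-trisubstituted C4=C5 olefin, which is the alkenyl-metal/aldehyde retron. Three syn-periplanar units of ring A (Z-C4=C5, the cis C1–C10 epoxide, the cis C6–C7 lactone junction) fold the seco chain so that C3 meets C4.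
- Ring B is made first by an indium Barbier allylation/lactonisation across C6–C7. The partners are a Z-β-iodoenal (C4–C6, C15; from but-2-yne-1,4-diol) and a (Z)-2-(bromomethyl)enoate (C11–C13, C7–C10, C1–C3) whose C8 stereocentre comes from methyl (R)-glycidate.
- Ring C is made second by Shi epoxidation of the Z-C1=C10 olefin. That olefin comes from an α-iodo Wittig olefination and a copper-catalysed alkenyl-Grignard opening of the glycidate (C9–C10 bond).
- Ring order: lactone B (step 11), then epoxide C (step 15), then carbocycle A (step 17); acetylation and one desilylation finish the synthesis.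

Key step: step 17

Remark (assumption): methyl glycidate (both enantiomers), the D-fructose-derived Shi ketone and 3-[(4-methoxybenzyl)oxy]propan-1-ol are taken as commercial. The CIP letters of C6 and C7 change along the route only through priority changes (iodine on C4, silicon on O8), never through inversion.

## Route

Step 1
Reactants: 1 but-2-yne-1,4-diol
Product: 2 4-[(tert-butyldiphenylsilyl)oxy]but-2-yn-1-ol
Conditions: TBDPSCl (0.3 equiv), imidazole, DMF, 0 °C → rt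
Reagents that add atoms: tert-butyl(chloro)diphenylsilane, CC(C)(C)[Si](Cl)(c1ccccc1)c1ccccc1
Why: Silyl ether formation on a symmetrical diol used in excess should give mainly the mono-ether; no stereocentre is involved.

Step 2
Reactants: 2 4-[(tert-butyldiphenylsilyl)oxy]but-2-yn-1-ol
Product: 4 (Z)-4-[(tert-butyldiphenylsilyl)oxy]-3-iodobut-2-en-1-ol, via cyclic alkenylalanate 3 (not isolated)
Conditions: NaAlH2(OCH2CH2OMe)2 (Red-Al), THF, 0 °C; then I2, −78 °C → 0 °C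
Reagents that add atoms: iodine, II
Why: Hydroxyl-directed trans-hydroalumination of the propargylic alcohol puts aluminium on the distal alkyne carbon in a five-membered alanate, and iodinolysis with retention gives the Z-iodoalkene with iodine (future C4) cis to the carbinol carbon (future C6).

Step 3
Reactants: 4 (Z)-4-[(tert-butyldiphenylsilyl)oxy]-3-iodobut-2-en-1-ol
Product: 5 (Z)-4-[(tert-butyldiphenylsilyl)oxy]-3-iodobut-2-enal
Conditions: MnO2, CH2Cl2, rt, dark; used at once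
Reagents that add atoms: none
Why: Allylic alcohol oxidation with MnO2 is neutral and should leave the Z-iodoalkene geometry intact.

Step 4
Reactants: 6 3-[(4-methoxybenzyl)oxy]propan-1-ol
Product: 7 3-[(4-methoxybenzyl)oxy]propanal
Conditions: Dess–Martin periodinane, NaHCO3, CH2Cl2, 0 °C → rt
Reagents that add atoms: none
Why: Buffered Dess–Martin oxidation of a primary alcohol should give the aldehyde without β-elimination of the ether.

Step 5
Reactants: 7 3-[(4-methoxybenzyl)oxy]propanal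
Product: 8 1-({[(3Z)-4-iodopent-3-en-1-yl]oxy}methyl)-4-methoxybenzene
Conditions: EtPPh3I, n-BuLi, THF, 0 °C; I2, −78 °C; NaN(SiMe3)2, −20 °C; then 7, −78 °C → rt
Reagents that add atoms: ethyltriphenylphosphonium iodide, CC[P+](c1ccccc1)(c1ccccc1)c1ccccc1.[I-]; iodine, II
Why: The α-iodo Wittig olefination (Stork–Zhao type) with the non-stabilised iodoethylidene ylide should give the Z-2-iodo-2-alkene, iodine cis to the chain, which fixes the later cis relation of C9 and C2.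

Step 6
Reactants: 8 1-({[(3Z)-4-iodopent-3-en-1-yl]oxy}methyl)-4-methoxybenzene; 9 methyl (2R)-oxirane-2-carboxylate
Product: 11 methyl (2R,4Z)-2-hydroxy-7-[(4-methoxybenzyl)oxy]-4-methylhept-4-enoate, via alkenylmagnesium chloride 10 (not isolated)
Conditions: i-PrMgCl·LiCl, THF, 0 °C → rt; then CuI (10 mol%), 9, −40 °C → −20 °C; aq NH4Cl
Reagents that add atoms: none
Why: Iodine–magnesium exchange keeps the olefin geometry, and the copper-catalysed Grignard opens the glycidate by SN2 attack at the CH2 carbon only, so C8 is taken unchanged from the chiral pool.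

Step 7
Reactants: 11 methyl (2R,4Z)-2-hydroxy-7-[(4-methoxybenzyl)oxy]-4-methylhept-4-enoate
Product: 12 methyl (2R,4Z)-2-[(tert-butyldimethylsilyl)oxy]-7-[(4-methoxybenzyl)oxy]-4-methylhept-4-enoate
Conditions: TBSCl, imidazole, DMF, rt
Reagents that add atoms: tert-butyl(chloro)dimethylsilane, CC(C)(C)[Si](C)(C)Cl
Why: Standard silylation of the secondary alcohol; the stereocentre is not touched.

Step 8
Reactants: 12 methyl (2R,4Z)-2-[(tert-butyldimethylsilyl)oxy]-7-[(4-methoxybenzyl)oxy]-4-methylhept-4-enoate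
Product: 13 (2R,4Z)-2-[(tert-butyldimethylsilyl)oxy]-7-[(4-methoxybenzyl)oxy]-4-methylhept-4-enal
Conditions: i-Bu2AlH, CH2Cl2, −78 °C; aq potassium sodium tartrate
Reagents that add atoms: none
Why: Half-reduction of an α-silyloxy methyl ester stops at the aldehyde because the tetrahedral aluminate is stable at −78 °C; C8 is not epimerised.

Step 9
Reactants: 13 (2R,4Z)-2-[(tert-butyldimethylsilyl)oxy]-7-[(4-methoxybenzyl)oxy]-4-methylhept-4-enal; 14 methyl acrylate
Product: 15 methyl (4R,6Z)-4-[(tert-butyldimethylsilyl)oxy]-3-hydroxy-9-[(4-methoxybenzyl)oxy]-6-methyl-2-methylidenenon-6-enoate (both C3 epimers)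
Conditions: DABCO (1 equiv), MeOH (cat.), neat 14, rt
Reagents that add atoms: none
Why: Morita–Baylis–Hillman reaction; the new carbinol centre (future C7) forms as a mixture, which does not matter because it becomes sp2 in step 10.

Step 10
Reactants: 15 methyl (4R,6Z)-4-[(tert-butyldimethylsilyl)oxy]-3-hydroxy-9-[(4-methoxybenzyl)oxy]-6-methyl-2-methylidenenon-6-enoate
Product: 16 methyl (2Z,4R,6Z)-2-(bromomethyl)-4-[(tert-butyldimethylsilyl)oxy]-9-[(4-methoxybenzyl)oxy]-6-methylnona-2,6-dienoate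
Conditions: NBS, Me2S, CH2Cl2, −20 °C → rt
Reagents that add atoms: N-bromosuccinimide, O=C1CCC(=O)N1Br
Why: Corey–Kim-type activation of the alcohol and SN2' attack of bromide should give the (Z)-2-(bromomethyl)enoate (chain cis to CH2Br), as the isolated trisubstituted olefin is inert to the sulfonium reagent.

Step 11
Reactants: 16 methyl (2Z,4R,6Z)-2-(bromomethyl)-4-[(tert-butyldimethylsilyl)oxy]-9-[(4-methoxybenzyl)oxy]-6-methylnona-2,6-dienoate; 5 (Z)-4-[(tert-butyldiphenylsilyl)oxy]-3-iodobut-2-enal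
Product: 18 (4S,5R)-4-[(1R,3Z)-1-[(tert-butyldimethylsilyl)oxy]-6-[(4-methoxybenzyl)oxy]-3-methylhex-3-en-1-yl]-5-[(1Z)-3-[(tert-butyldiphenylsilyl)oxy]-2-iodoprop-1-en-1-yl]-3-methylideneoxolan-2-one, via hydroxy ester 17 (not isolated)
Conditions: In powder, THF/H2O (1:1), rt; then PPTS (cat.), toluene, 60 °C
Reagents that add atoms: none
Why: In this Barbier allylation the Z-locked 2-(methoxycarbonyl)allylindium should react through a closed chair transition state with the enal residue equatorial, giving the syn adduct and hence the cis C6/C7 lactone; with H8 held in the olefin plane by A(1,3) strain the aldehyde is expected to attack C7 anti to the C9 chain and gauche to the small silyloxy group, relaying C8 to C7 and C6, and acid-catalysed 5-exo-trig lactonisation of the 6-OH then closes ring B.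

Step 12
Reactants: 18 (4S,5R)-4-[(1R,3Z)-1-[(tert-butyldimethylsilyl)oxy]-6-[(4-methoxybenzyl)oxy]-3-methylhex-3-en-1-yl]-5-[(1Z)-3-[(tert-butyldiphenylsilyl)oxy]-2-iodoprop-1-en-1-yl]-3-methylideneoxolan-2-one
Product: 19 (4R,5R)-4-[(1R,3Z)-1-hydroxy-6-[(4-methoxybenzyl)oxy]-3-methylhex-3-en-1-yl]-5-[(1Z)-3-[(tert-butyldiphenylsilyl)oxy]-2-iodoprop-1-en-1-yl]-3-methylideneoxolan-2-one
Conditions: HF·pyridine, pyridine, THF, 0 °C → rt
Reagents that add atoms: none
Why: Buffered HF should cleave the secondary TBS ether while the primary TBDPS ether and the PMB ether survive, and the mildly acidic medium should not trigger translactonisation to O8.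

Step 13
Reactants: 19 (4R,5R)-4-[(1R,3Z)-1-hydroxy-6-[(4-methoxybenzyl)oxy]-3-methylhex-3-en-1-yl]-5-[(1Z)-3-[(tert-butyldiphenylsilyl)oxy]-2-iodoprop-1-en-1-yl]-3-methylideneoxolan-2-one
Product: 20 (1R,3Z)-1-{(2R,3R)-2-[(1Z)-3-[(tert-butyldiphenylsilyl)oxy]-2-iodoprop-1-en-1-yl]-4-methylidene-5-oxooxolan-3-yl}-6-[(4-methoxybenzyl)oxy]-3-methylhex-3-en-1-yl 2-methylprop-2-enoate
Conditions: methacrylic anhydride, Et3N, DMAP (cat.), CH2Cl2, 0 °C → rt
Reagents that add atoms: methacrylic anhydride, C=C(C)C(=O)OC(=O)C(C)=C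
Why: DMAP-catalysed acylation of the only free hydroxyl installs the C8 ester with retention and should be faster than base-induced translactonisation.

Step 14
Reactants: 20 (1R,3Z)-1-{(2R,3R)-2-[(1Z)-3-[(tert-butyldiphenylsilyl)oxy]-2-iodoprop-1-en-1-yl]-4-methylidene-5-oxooxolan-3-yl}-6-[(4-methoxybenzyl)oxy]-3-methylhex-3-en-1-yl 2-methylprop-2-enoate
Product: 21 (1R,3Z)-1-{(2R,3R)-2-[(1Z)-3-[(tert-butyldiphenylsilyl)oxy]-2-iodoprop-1-en-1-yl]-4-methylidene-5-oxooxolan-3-yl}-6-hydroxy-3-methylhex-3-en-1-yl 2-methylprop-2-enoate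
Conditions: DDQ, CH2Cl2/pH 7 phosphate buffer, 0 °C
Reagents that add atoms: none
Why: Oxidative PMB cleavage is neutral and frees a primary homoallylic (not allylic) alcohol, which DDQ should not oxidise further.

Step 15
Reactants: 21 (1R,3Z)-1-{(2R,3R)-2-[(1Z)-3-[(tert-butyldiphenylsilyl)oxy]-2-iodoprop-1-en-1-yl]-4-methylidene-5-oxooxolan-3-yl}-6-hydroxy-3-methylhex-3-en-1-yl 2-methylprop-2-enoate
Product: 22 (1R)-1-{(2R,3R)-2-[(1Z)-3-[(tert-butyldiphenylsilyl)oxy]-2-iodoprop-1-en-1-yl]-4-methylidene-5-oxooxolan-3-yl}-2-[(2S,3R)-3-(2-hydroxyethyl)-2-methyloxiran-2-yl]ethyl 2-methylprop-2-enoate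
Conditions: D-fructose-derived Shi ketone (1 equiv), KHSO5 (Oxone), NaHCO3, MeCN/aq Na2EDTA, 0 °C, pH about 8
Reagents that add atoms: potassium peroxymonosulfate (Oxone), [K+].[O-]S(=O)(=O)OO
Why: Shi epoxidation by the chiral dioxirane (spiro transition state) is reagent-controlled and stereospecific, so the Z-olefin gives the cis-epoxide with the (1R,10S) sense expected by analogy with 1-phenylcyclohexene giving the (R,R)-oxide, and only the electron-rich C1=C10 olefin should react.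

Step 16
Reactants: 22 (1R)-1-{(2R,3R)-2-[(1Z)-3-[(tert-butyldiphenylsilyl)oxy]-2-iodoprop-1-en-1-yl]-4-methylidene-5-oxooxolan-3-yl}-2-[(2S,3R)-3-(2-hydroxyethyl)-2-methyloxiran-2-yl]ethyl 2-methylprop-2-enoate
Product: 23 (1R)-1-{(2R,3R)-2-[(1Z)-3-[(tert-butyldiphenylsilyl)oxy]-2-iodoprop-1-en-1-yl]-4-methylidene-5-oxooxolan-3-yl}-2-[(2S,3R)-2-methyl-3-(2-oxoethyl)oxiran-2-yl]ethyl 2-methylprop-2-enoate
Conditions: Dess–Martin periodinane, NaHCO3, CH2Cl2, 0 °C; used crude without chromatography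
Reagents that add atoms: none
Why: Buffered Dess–Martin oxidation is non-basic, so the β,γ-epoxy aldehyde should form without enolisation and epoxide opening, provided it is used at once.

Step 17
Reactants: 23 (1R)-1-{(2R,3R)-2-[(1Z)-3-[(tert-butyldiphenylsilyl)oxy]-2-iodoprop-1-en-1-yl]-4-methylidene-5-oxooxolan-3-yl}-2-[(2S,3R)-2-methyl-3-(2-oxoethyl)oxiran-2-yl]ethyl 2-methylprop-2-enoate
Product: 24 (1R,3S,4Z,6S,7R,8R,10S)-15-[(tert-butyldiphenylsilyl)oxy]-1,10-epoxy-3-hydroxy-8-(methacryloyloxy)germacra-4,11(13)-dien-12,6-olide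
Conditions: CrCl2 (15 equiv), NiCl2 (0.15 equiv), degassed DMSO/THF (3:1), rt, 23 added over 12 h (final 2 mM)
Reagents that add atoms: none
Why: The C4–I bond adds oxidatively to zerovalent nickel (from NiCl2 and CrCl2), the alkenyl group is passed to trivalent chromium, and the alkenylchromium adds to the chromium-bound C3 aldehyde, forming C3–C4 with retention of the Z-olefin; the closest known reaction type is the intramolecular Nozaki–Hiyama–Kishi alkenyl iodide–aldehyde coupling used for nine- and ten-membered carbocycles. Ring A closes in a 10-exo-trig mode and is the last ring formed, lactone B and epoxide C being in place. Closure is helped by the three syn-periplanar units of the seco chain (Z-C4=C5, cis C1–C10 epoxide, cis C6–C7 junction), which bring C3 close to C4. The new C3 stereocentre is set by macrocyclic conformational control: A(1,3) strain across the Z-olefin puts the aldehyde hydrogen in the olefin plane toward C6, and the C2 and C7 ring bonds must leave that plane on the same face for the short C7–C10/C1–C2 bridge to close, so the carbonyl oxygen is expected on the face of the lactone oxygen O6 (3,6-cis, 3S). The step needs chemoselectivity for the aldehyde over lactone, methacrylate, exo-methylene and epoxide, which the non-basic, aldehyde-selective alkenylchromium secures, and it needs cyclisation to outrun oligomerisation, which slow addition at high dilution secures.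

Step 18
Reactants: 24 (1R,3S,4Z,6S,7R,8R,10S)-15-[(tert-butyldiphenylsilyl)oxy]-1,10-epoxy-3-hydroxy-8-(methacryloyloxy)germacra-4,11(13)-dien-12,6-olide
Product: 25 (1R,3S,4Z,6S,7R,8R,10S)-3-acetoxy-15-[(tert-butyldiphenylsilyl)oxy]-1,10-epoxy-8-(methacryloyloxy)germacra-4,11(13)-dien-12,6-olide
Conditions: Ac2O, pyridine, DMAP (cat.), CH2Cl2, 0 °C
Reagents that add atoms: acetic anhydride, CC(=O)OC(C)=O
Why: Acylation of the only free hydroxyl occurs at oxygen with retention at C3 under conditions the epoxide tolerates.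

Step 19
Reactants: 25 (1R,3S,4Z,6S,7R,8R,10S)-3-acetoxy-15-[(tert-butyldiphenylsilyl)oxy]-1,10-epoxy-8-(methacryloyloxy)germacra-4,11(13)-dien-12,6-olide
Product: 26 (1R,3S,4Z,6S,7R,8R,10S)-3-acetoxy-1,10-epoxy-15-hydroxy-8-(methacryloyloxy)germacra-4,11(13)-dien-12,6-olide (CNP0319155.2)
Conditions: Bu4NF/AcOH (1:1), THF, 0 °C → rt
Reagents that add atoms: none
Why: Acetic acid-buffered fluoride desilylation is near neutral, so the epoxide should not open transannularly, the acetate should not migrate from O3 to O15, and the two Michael acceptors should survive.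

## Compound list

1 | but-2-yne-1,4-diol | OCC#CCO | starting material
2 | 4-[(tert-butyldiphenylsilyl)oxy]but-2-yn-1-ol | OCC#CCO[Si](c1ccccc1)(c1ccccc1)C(C)(C)C | intermediate
3 | sodium cyclic alkenylalanate (2,2-bis(2-methoxyethoxy)-1,2-oxaaluminol-3-ene ate complex, C3 bearing CH2OTBDPS) | [Na+].COCCO[Al-]1(OCCOC)OCC=C1CO[Si](c1ccccc1)(c1ccccc1)C(C)(C)C | intermediate
4 | (Z)-4-[(tert-butyldiphenylsilyl)oxy]-3-iodobut-2-en-1-ol | OC/C=C(\I)CO[Si](c1ccccc1)(c1ccccc1)C(C)(C)C | intermediate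
5 | (Z)-4-[(tert-butyldiphenylsilyl)oxy]-3-iodobut-2-enal | O=C/C=C(\I)CO[Si](c1ccccc1)(c1ccccc1)C(C)(C)C | intermediate
6 | 3-[(4-methoxybenzyl)oxy]propan-1-ol | OCCCOCc1ccc(OC)cc1 | starting material
7 | 3-[(4-methoxybenzyl)oxy]propanal | O=CCCOCc1ccc(OC)cc1 | intermediate
8 | 1-({[(3Z)-4-iodopent-3-en-1-yl]oxy}methyl)-4-methoxybenzene | C/C(I)=C/CCOCc1ccc(OC)cc1 | intermediate
9 | methyl (2R)-oxirane-2-carboxylate | COC(=O)[C@H]1CO1 | starting material
10 | chloro{(2Z)-5-[(4-methoxybenzyl)oxy]pent-2-en-2-yl}magnesium | C/C([Mg]Cl)=C/CCOCc1ccc(OC)cc1 | intermediate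
11 | methyl (2R,4Z)-2-hydroxy-7-[(4-methoxybenzyl)oxy]-4-methylhept-4-enoate | COC(=O)[C@H](O)C/C(C)=C\CCOCc1ccc(OC)cc1 | intermediate
12 | methyl (2R,4Z)-2-[(tert-butyldimethylsilyl)oxy]-7-[(4-methoxybenzyl)oxy]-4-methylhept-4-enoate | COC(=O)[C@H](O[Si](C)(C)C(C)(C)C)C/C(C)=C\CCOCc1ccc(OC)cc1 | intermediate
13 | (2R,4Z)-2-[(tert-butyldimethylsilyl)oxy]-7-[(4-methoxybenzyl)oxy]-4-methylhept-4-enal | O=C[C@H](O[Si](C)(C)C(C)(C)C)C/C(C)=C\CCOCc1ccc(OC)cc1 | intermediate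
14 | methyl acrylate | C=CC(=O)OC | starting material
15 | methyl (4R,6Z)-4-[(tert-butyldimethylsilyl)oxy]-3-hydroxy-9-[(4-methoxybenzyl)oxy]-6-methyl-2-methylidenenon-6-enoate (C3 epimers) | COC(=O)C(=C)C(O)[C@H](O[Si](C)(C)C(C)(C)C)C/C(C)=C\CCOCc1ccc(OC)cc1 | intermediate
16 | methyl (2Z,4R,6Z)-2-(bromomethyl)-4-[(tert-butyldimethylsilyl)oxy]-9-[(4-methoxybenzyl)oxy]-6-methylnona-2,6-dienoate | COC(=O)/C(CBr)=C/[C@H](O[Si](C)(C)C(C)(C)C)C/C(C)=C\CCOCc1ccc(OC)cc1 | intermediate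
17 | methyl (3S,4R,5Z)-3-[(1R,3Z)-1-[(tert-butyldimethylsilyl)oxy]-6-[(4-methoxybenzyl)oxy]-3-methylhex-3-en-1-yl]-7-[(tert-butyldiphenylsilyl)oxy]-4-hydroxy-6-iodo-2-methylidenehept-5-enoate | COC(=O)C(=C)[C@@H]([C@@H](O)/C=C(\I)CO[Si](c1ccccc1)(c1ccccc1)C(C)(C)C)[C@H](O[Si](C)(C)C(C)(C)C)C/C(C)=C\CCOCc1ccc(OC)cc1 | intermediate
18 | (4S,5R)-4-[(1R,3Z)-1-[(tert-butyldimethylsilyl)oxy]-6-[(4-methoxybenzyl)oxy]-3-methylhex-3-en-1-yl]-5-[(1Z)-3-[(tert-butyldiphenylsilyl)oxy]-2-iodoprop-1-en-1-yl]-3-methylideneoxolan-2-one | C=C1C(=O)O[C@@H](/C=C(\I)CO[Si](c2ccccc2)(c2ccccc2)C(C)(C)C)[C@H]1[C@H](O[Si](C)(C)C(C)(C)C)C/C(C)=C\CCOCc1ccc(OC)cc1 | intermediate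
19 | (4R,5R)-4-[(1R,3Z)-1-hydroxy-6-[(4-methoxybenzyl)oxy]-3-methylhex-3-en-1-yl]-5-[(1Z)-3-[(tert-butyldiphenylsilyl)oxy]-2-iodoprop-1-en-1-yl]-3-methylideneoxolan-2-one | C=C1C(=O)O[C@@H](/C=C(\I)CO[Si](c2ccccc2)(c2ccccc2)C(C)(C)C)[C@H]1[C@H](O)C/C(C)=C\CCOCc1ccc(OC)cc1 | intermediate
20 | (1R,3Z)-1-{(2R,3R)-2-[(1Z)-3-[(tert-butyldiphenylsilyl)oxy]-2-iodoprop-1-en-1-yl]-4-methylidene-5-oxooxolan-3-yl}-6-[(4-methoxybenzyl)oxy]-3-methylhex-3-en-1-yl 2-methylprop-2-enoate | C=C1C(=O)O[C@@H](/C=C(\I)CO[Si](c2ccccc2)(c2ccccc2)C(C)(C)C)[C@H]1[C@H](OC(=O)C(C)=C)C/C(C)=C\CCOCc1ccc(OC)cc1 | intermediate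
21 | (1R,3Z)-1-{(2R,3R)-2-[(1Z)-3-[(tert-butyldiphenylsilyl)oxy]-2-iodoprop-1-en-1-yl]-4-methylidene-5-oxooxolan-3-yl}-6-hydroxy-3-methylhex-3-en-1-yl 2-methylprop-2-enoate | C=C1C(=O)O[C@@H](/C=C(\I)CO[Si](c2ccccc2)(c2ccccc2)C(C)(C)C)[C@H]1[C@H](OC(=O)C(C)=C)C/C(C)=C\CCO | intermediate
22 | (1R)-1-{(2R,3R)-2-[(1Z)-3-[(tert-butyldiphenylsilyl)oxy]-2-iodoprop-1-en-1-yl]-4-methylidene-5-oxooxolan-3-yl}-2-[(2S,3R)-3-(2-hydroxyethyl)-2-methyloxiran-2-yl]ethyl 2-methylprop-2-enoate | C=C1C(=O)O[C@@H](/C=C(\I)CO[Si](c2ccccc2)(c2ccccc2)C(C)(C)C)[C@H]1[C@H](OC(=O)C(C)=C)C[C@]1(C)O[C@@H]1CCO | intermediate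
23 | (1R)-1-{(2R,3R)-2-[(1Z)-3-[(tert-butyldiphenylsilyl)oxy]-2-iodoprop-1-en-1-yl]-4-methylidene-5-oxooxolan-3-yl}-2-[(2S,3R)-2-methyl-3-(2-oxoethyl)oxiran-2-yl]ethyl 2-methylprop-2-enoate | C=C1C(=O)O[C@@H](/C=C(\I)CO[Si](c2ccccc2)(c2ccccc2)C(C)(C)C)[C@H]1[C@H](OC(=O)C(C)=C)C[C@]1(C)O[C@@H]1CC=O | intermediate
24 | (1R,3S,4Z,6S,7R,8R,10S)-15-[(tert-butyldiphenylsilyl)oxy]-1,10-epoxy-3-hydroxy-8-(methacryloyloxy)germacra-4,11(13)-dien-12,6-olide | C=C(C)C(=O)O[C@@H]1C[C@]2(C)O[C@@H]2C[C@H](O)/C(CO[Si](c2ccccc2)(c2ccccc2)C(C)(C)C)=C\[C@@H]2OC(=O)C(=C)[C@@H]21 | intermediate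
25 | (1R,3S,4Z,6S,7R,8R,10S)-3-acetoxy-15-[(tert-butyldiphenylsilyl)oxy]-1,10-epoxy-8-(methacryloyloxy)germacra-4,11(13)-dien-12,6-olide | C=C(C)C(=O)O[C@@H]1C[C@]2(C)O[C@@H]2C[C@H](OC(C)=O)/C(CO[Si](c2ccccc2)(c2ccccc2)C(C)(C)C)=C\[C@@H]2OC(=O)C(=C)[C@@H]21 | intermediate
26 | (1R,3S,4Z,6S,7R,8R,10S)-3-acetoxy-1,10-epoxy-15-hydroxy-8-(methacryloyloxy)germacra-4,11(13)-dien-12,6-olide (CNP0319155.2) | C=C(C)C(=O)O[C@@H]1C[C@]2(C)O[C@@H]2C[C@H](OC(C)=O)/C(CO)=C\[C@@H]2OC(=O)C(=C)[C@@H]21 | target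

## Step count and risks

Total step count: 19. Longest linear sequence: 16 steps (6 to 26, steps 4–19); the iodoenal branch (steps 1–3) joins at step 11.

Steps most likely to fail:

Step 17. Besides oligomerisation, the alkenylchromium may add to the other face of the C3 aldehyde, because the macrocyclic conformational preference is a prediction. The fallback sets out from 23: if the closure gives mainly the (3R)-carbinol, (1R,3R,4Z,6S,7R,8R,10S)-15-[(tert-butyldiphenylsilyl)oxy]-1,10-epoxy-3-hydroxy-8-(methacryloyloxy)germacra-4,11(13)-dien-12,6-olide F1, the acetate is not put on by acylation. Instead a Mitsunobu esterification with acetic acid (PPh3, diisopropyl azodicarboxylate, toluene, 0 °C) installs it with SN2 inversion at the allylic C3, and the route is rejoined at 25.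

Step 11. The aldehyde may attack the other diastereoface of the allylindium (anti to the silyloxy group instead of anti to the C9 chain), which would give C6 and C7 in the mirror-image sense relative to C8. The fallback is a configurational relay that sets out from 8 and uses the other glycidate enantiomer, methyl (2S)-oxirane-2-carboxylate F2. Steps 6–10 run in the same way and should give the hydroxy ester methyl (2S,4Z)-2-hydroxy-7-[(4-methoxybenzyl)oxy]-4-methylhept-4-enoate F3, its silyl ether methyl (2S,4Z)-2-[(tert-butyldimethylsilyl)oxy]-7-[(4-methoxybenzyl)oxy]-4-methylhept-4-enoate F4, the aldehyde (2S,4Z)-2-[(tert-butyldimethylsilyl)oxy]-7-[(4-methoxybenzyl)oxy]-4-methylhept-4-enal F5, the Morita–Baylis–Hillman adduct methyl (4S,6Z)-4-[(tert-butyldimethylsilyl)oxy]-3-hydroxy-9-[(4-methoxybenzyl)oxy]-6-methyl-2-methylidenenon-6-enoate F6 and the bromide methyl (2Z,4S,6Z)-2-(bromomethyl)-4-[(tert-butyldimethylsilyl)oxy]-9-[(4-methoxybenzyl)oxy]-6-methylnona-2,6-dienoate F7. With the reversed facial preference, F7 and 5 would give, through the 8-epi hydroxy ester methyl (3S,4R,5Z)-3-[(1S,3Z)-1-[(tert-butyldimethylsilyl)oxy]-6-[(4-methoxybenzyl)oxy]-3-methylhex-3-en-1-yl]-7-[(tert-butyldiphenylsilyl)oxy]-4-hydroxy-6-iodo-2-methylidenehept-5-enoate F8, the 8-epi lactone (4S,5R)-4-[(1S,3Z)-1-[(tert-butyldimethylsilyl)oxy]-6-[(4-methoxybenzyl)oxy]-3-methylhex-3-en-1-yl]-5-[(1Z)-3-[(tert-butyldiphenylsilyl)oxy]-2-iodoprop-1-en-1-yl]-3-methylideneoxolan-2-one F9, which has the correct C6 and C7. Desilylation as in step 12 gives the 8-epi alcohol (4R,5R)-4-[(1S,3Z)-1-hydroxy-6-[(4-methoxybenzyl)oxy]-3-methylhex-3-en-1-yl]-5-[(1Z)-3-[(tert-butyldiphenylsilyl)oxy]-2-iodoprop-1-en-1-yl]-3-methylideneoxolan-2-one F10. A Mitsunobu esterification with methacrylic acid (PPh3, diisopropyl azodicarboxylate) then inverts C8 and comes back to the route at 20.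

Step 15. The dioxirane may also oxidise the alkenyl iodide, or the reagent-controlled face selectivity on the Z-trisubstituted olefin may be modest. The fallback uses substrate control and sets out from 19: hydroxyl-directed epoxidation of the free C8 homoallylic alcohol with VO(acac)2 (cat.) and t-BuOOH in CH2Cl2. A chair-like vanadate transition state with the carbinol substituent (C7) equatorial and C1 anti to C8 (avoiding A(1,3) strain with C2) should deliver oxygen to the face that gives the (1R,10S)-epoxy alcohol (4R,5R)-4-{(1R)-1-hydroxy-2-[(2S,3R)-3-{2-[(4-methoxybenzyl)oxy]ethyl}-2-methyloxiran-2-yl]ethyl}-5-[(1Z)-3-[(tert-butyldiphenylsilyl)oxy]-2-iodoprop-1-en-1-yl]-3-methylideneoxolan-2-one F11. Methacryloylation as in step 13 gives the ester (1R)-1-{(2R,3R)-2-[(1Z)-3-[(tert-butyldiphenylsilyl)oxy]-2-iodoprop-1-en-1-yl]-4-methylidene-5-oxooxolan-3-yl}-2-[(2S,3R)-3-{2-[(4-methoxybenzyl)oxy]ethyl}-2-methyloxiran-2-yl]ethyl 2-methylprop-2-enoate F12, and DDQ cleavage as in step 14 comes back to the route at 22.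

Further compounds
F1 | step 17 | (1R,3R,4Z,6S,7R,8R,10S)-15-[(tert-butyldiphenylsilyl)oxy]-1,10-epoxy-3-hydroxy-8-(methacryloyloxy)germacra-4,11(13)-dien-12,6-olide | C=C(C)C(=O)O[C@@H]1C[C@]2(C)O[C@@H]2C[C@@H](O)/C(CO[Si](c2ccccc2)(c2ccccc2)C(C)(C)C)=C\[C@@H]2OC(=O)C(=C)[C@@H]21
F2 | step 11 | methyl (2S)-oxirane-2-carboxylate | COC(=O)[C@@H]1CO1
F3 | step 11 | methyl (2S,4Z)-2-hydroxy-7-[(4-methoxybenzyl)oxy]-4-methylhept-4-enoate | COC(=O)[C@@H](O)C/C(C)=C\CCOCc1ccc(OC)cc1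
F4 | step 11 | methyl (2S,4Z)-2-[(tert-butyldimethylsilyl)oxy]-7-[(4-methoxybenzyl)oxy]-4-methylhept-4-enoate | COC(=O)[C@@H](O[Si](C)(C)C(C)(C)C)C/C(C)=C\CCOCc1ccc(OC)cc1
F5 | step 11 | (2S,4Z)-2-[(tert-butyldimethylsilyl)oxy]-7-[(4-methoxybenzyl)oxy]-4-methylhept-4-enal | O=C[C@@H](O[Si](C)(C)C(C)(C)C)C/C(C)=C\CCOCc1ccc(OC)cc1
F6 | step 11 | methyl (4S,6Z)-4-[(tert-butyldimethylsilyl)oxy]-3-hydroxy-9-[(4-methoxybenzyl)oxy]-6-methyl-2-methylidenenon-6-enoate (C3 epimers) | COC(=O)C(=C)C(O)[C@@H](O[Si](C)(C)C(C)(C)C)C/C(C)=C\CCOCc1ccc(OC)cc1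
F7 | step 11 | methyl (2Z,4S,6Z)-2-(bromomethyl)-4-[(tert-butyldimethylsilyl)oxy]-9-[(4-methoxybenzyl)oxy]-6-methylnona-2,6-dienoate | COC(=O)/C(CBr)=C/[C@@H](O[Si](C)(C)C(C)(C)C)C/C(C)=C\CCOCc1ccc(OC)cc1
F8 | step 11 | methyl (3S,4R,5Z)-3-[(1S,3Z)-1-[(tert-butyldimethylsilyl)oxy]-6-[(4-methoxybenzyl)oxy]-3-methylhex-3-en-1-yl]-7-[(tert-butyldiphenylsilyl)oxy]-4-hydroxy-6-iodo-2-methylidenehept-5-enoate | COC(=O)C(=C)[C@@H]([C@@H](O)/C=C(\I)CO[Si](c1ccccc1)(c1ccccc1)C(C)(C)C)[C@@H](O[Si](C)(C)C(C)(C)C)C/C(C)=C\CCOCc1ccc(OC)cc1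
F9 | step 11 | (4S,5R)-4-[(1S,3Z)-1-[(tert-butyldimethylsilyl)oxy]-6-[(4-methoxybenzyl)oxy]-3-methylhex-3-en-1-yl]-5-[(1Z)-3-[(tert-butyldiphenylsilyl)oxy]-2-iodoprop-1-en-1-yl]-3-methylideneoxolan-2-one | C=C1C(=O)O[C@@H](/C=C(\I)CO[Si](c2ccccc2)(c2ccccc2)C(C)(C)C)[C@H]1[C@@H](O[Si](C)(C)C(C)(C)C)C/C(C)=C\CCOCc1ccc(OC)cc1
F10 | step 11 | (4R,5R)-4-[(1S,3Z)-1-hydroxy-6-[(4-methoxybenzyl)oxy]-3-methylhex-3-en-1-yl]-5-[(1Z)-3-[(tert-butyldiphenylsilyl)oxy]-2-iodoprop-1-en-1-yl]-3-methylideneoxolan-2-one | C=C1C(=O)O[C@@H](/C=C(\I)CO[Si](c2ccccc2)(c2ccccc2)C(C)(C)C)[C@H]1[C@@H](O)C/C(C)=C\CCOCc1ccc(OC)cc1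
F11 | step 15 | (4R,5R)-4-{(1R)-1-hydroxy-2-[(2S,3R)-3-{2-[(4-methoxybenzyl)oxy]ethyl}-2-methyloxiran-2-yl]ethyl}-5-[(1Z)-3-[(tert-butyldiphenylsilyl)oxy]-2-iodoprop-1-en-1-yl]-3-methylideneoxolan-2-one | C=C1C(=O)O[C@@H](/C=C(\I)CO[Si](c2ccccc2)(c2ccccc2)C(C)(C)C)[C@H]1[C@H](O)C[C@]1(C)O[C@@H]1CCOCc1ccc(OC)cc1
F12 | step 15 | (1R)-1-{(2R,3R)-2-[(1Z)-3-[(tert-butyldiphenylsilyl)oxy]-2-iodoprop-1-en-1-yl]-4-methylidene-5-oxooxolan-3-yl}-2-[(2S,3R)-3-{2-[(4-methoxybenzyl)oxy]ethyl}-2-methyloxiran-2-yl]ethyl 2-methylprop-2-enoate | C=C1C(=O)O[C@@H](/C=C(\I)CO[Si](c2ccccc2)(c2ccccc2)C(C)(C)C)[C@H]1[C@H](OC(=O)C(C)=C)C[C@]1(C)O[C@@H]1CCOCc1ccc(OC)cc1
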